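## Retrosynthetic overview

- The strategy rests on the C1–C8 bond, which joins two adjacent quaternary carbons in ring A (C1–C8–C7–C6–C5–C9) of the bicyclo[3.3.1]non-3-ene-2,9-dione; ring B (C1–C2–C3–C4–C5–C9) is the acylphloroglucinol ring.
- Endgame: the endo C7 prenyl group comes from an exocyclic C7 methylene (exo-face hydroboration, B-alkyl Suzuki coupling); the enol methyl ether and the catechol silyl ethers are hydrolysed last.
- Key disconnection C1–C8: anodic oxidation of the triketone enolate of a monocyclic dearomatised acylphloroglucinol and 6-endo closure onto a C5-bound 2-(trimethylsilylmethyl)prenyl group; ring B is there from the start, ring A is closed second.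
- Precursor: the C5 stereocentre is set by asymmetric phase-transfer alkylation of an arene in which C1 carries CO2Me and C3 the aroyl group, so C5 is the only ring carbon that can be alkylated (a prenyl-bearing and a geranyl-bearing carbon could not be told apart). De-methoxycarbonylation and C1 prenylation follow.
- Building blocks: methyl 2,4,6-trihydroxybenzoate and 3,4-dimethoxybenzoyl chloride (core), geranyl and prenyl bromide, and an allylsilane bromide made from ethyl 3-methylbut-2-enoate and (chloromethyl)trimethylsilane.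

Key step: step 12

Remark: carbons carry the numbers of the bicyclic product throughout (C1 prenyl-bearing, C3 aroyl-bearing, C5 geranyl-bearing, C9 the carbonyl between C1 and C5); Ar = 3,4-bis(tert-butyldimethylsilyloxy)phenyl, TBS = tert-butyldimethylsilyl.
Remark: the enol methyl ether of 23, 25 and 26 is drawn at O4 (the less hindered oxygen); an O2 regioisomer, should it form, gives the same product in step 15.

## Route

Step 1
Reactants: 1 ethyl 3-methylbut-2-enoate
Product: 3 ethyl 2-bromo-3-methylbut-2-enoate, via dibromo ester 2 (not isolated)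
Conditions: Br2, CH2Cl2, 0 °C; then Et3N, 40 °C
Reagents that add atoms: bromine, BrBr
Why: Bromine addition to the enoate followed by E1cB loss of the β-bromide (the acidic α-hydrogen is removed) is the standard addition–elimination route to α-bromo enoates.

Step 2
Reactants: 3 ethyl 2-bromo-3-methylbut-2-enoate; 4 (chloromethyl)trimethylsilane
Product: 7 ethyl 3-methyl-2-[(trimethylsilyl)methyl]but-2-enoate, via Grignard reagent 5 (not isolated), via organozinc chloride 6 (not isolated)
Conditions: 4, Mg, THF, reflux; ZnCl2, THF, 0 °C; then 3, Pd(PtBu3)2 (2 mol %), THF, 50 °C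
Reagents that add atoms: none
Why: Negishi cross-coupling of a (trimethylsilyl)methyl metal with a vinyl bromide is the classical entry to allylsilanes, the zinc reagent tolerates the ester and the bulky electron-rich palladium catalyst accepts the hindered bromide.

Step 3
Reactants: 7 ethyl 3-methyl-2-[(trimethylsilyl)methyl]but-2-enoate
Product: 8 3-methyl-2-[(trimethylsilyl)methyl]but-2-en-1-ol
Conditions: iBu2AlH, CH2Cl2, −78 → 0 °C; aq. potassium sodium tartrate
Reagents that add atoms: none
Why: 1,2-Reduction of the conjugated ester by iBu2AlH gives the allylic alcohol and leaves the allylsilane untouched.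

Step 4
Reactants: 8 3-methyl-2-[(trimethylsilyl)methyl]but-2-en-1-ol
Product: 9 [2-(bromomethyl)-3-methylbut-2-en-1-yl]trimethylsilane
Conditions: CBr4, PPh3, 2,6-lutidine, CH2Cl2, 0 °C
Reagents that add atoms: carbon tetrabromide, BrC(Br)(Br)Br
Why: The Appel bromination is neutral, so the acid-labile allylsilane survives and the primary allylic alcohol is displaced without allylic transposition.

Step 5
Reactants: 10 methyl 2,4,6-trihydroxybenzoate; 11 3,4-dimethoxybenzoyl chloride
Product: 12 methyl 3-(3,4-dimethoxybenzoyl)-2,4,6-trihydroxybenzoate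
Conditions: AlCl3, PhNO2, 25 → 60 °C; aq. HCl
Reagents that add atoms: none
Why: Friedel–Crafts acylation of the still strongly activated trihydroxybenzoate, whose two open positions are equivalent and whose product ketone deactivates the ring against a second acylation.

Step 6
Reactants: 12 methyl 3-(3,4-dimethoxybenzoyl)-2,4,6-trihydroxybenzoate
Product: 13 methyl 3-(3,4-dihydroxybenzoyl)-2,4,6-trihydroxybenzoate
Conditions: BBr3, CH2Cl2, −78 → 0 °C; then H2O
Reagents that add atoms: none
Why: BBr3 cleaves the two aryl methyl ethers at low temperature, where the chelated methyl ester, which needs more forcing conditions, is kept.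

Step 7
Reactants: 13 methyl 3-(3,4-dihydroxybenzoyl)-2,4,6-trihydroxybenzoate
Product: 14 methyl 3-[3,4-bis(tert-butyldimethylsilyloxy)benzoyl]-2,4,6-trihydroxybenzoate
Conditions: TBSCl (2.3 equiv), imidazole, DMF, 0 °C
Reagents that add atoms: tert-butyldimethylsilyl chloride, CC(C)(C)[Si](C)(C)Cl
Why: Each of the three phloroglucinol hydroxyls is hydrogen-bonded to an ortho carbonyl and any silyl ether formed there is hydrolysed on work-up, so silylation should stop at the two free catechol hydroxyls.

Step 8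
Reactants: 14 methyl 3-[3,4-bis(tert-butyldimethylsilyloxy)benzoyl]-2,4,6-trihydroxybenzoate; 15 geranyl bromide
Product: 16 methyl 3-[3,4-bis(tert-butyldimethylsilyloxy)benzoyl]-5-[(2E)-3,7-dimethylocta-2,6-dien-1-yl]-2,4,6-trihydroxybenzoate
Conditions: DBU, THF, 0 → 25 °C
Reagents that add atoms: none
Why: C-Alkylation of the phenolate with an allylic bromide under DBU is the usual C-geranylation of acylphloroglucinols, and C5 is the only ring carbon still unsubstituted, so the site is unambiguous and the silyl ethers are not exposed to hydroxide.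

Step 9
Reactants: 16 methyl 3-[3,4-bis(tert-butyldimethylsilyloxy)benzoyl]-5-geranyl-2,4,6-trihydroxybenzoate; 9 [2-(bromomethyl)-3-methylbut-2-en-1-yl]trimethylsilane
Product: 17 methyl (5S)-3-[3,4-bis(tert-butyldimethylsilyloxy)benzoyl]-5-geranyl-2,4-dihydroxy-5-{3-methyl-2-[(trimethylsilyl)methyl]but-2-en-1-yl}-6-oxocyclohexa-1,3-diene-1-carboxylate
Conditions: N-(9-anthracenylmethyl)-O-allylcinchoninium or -cinchonidinium bromide (10 mol %; the pseudo-enantiomer that leads to the 5S series), Cs2CO3, toluene/CH2Cl2, −30 °C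
Reagents that add atoms: none
Why: Proposed new method: in the caesium dianion of 16 only C5 is a nucleophilic ring carbon (C1 and C3 carry acyl groups), so SN2 attack on the allylic bromide must dearomatise there; tight ion pairing of the delocalised anion with the rigid cinchona-derived cation, whose two flanks meet an aroyl and a methoxycarbonyl group, is expected to expose one face of C5 and set the (S) centre (the pseudo-enantiomer of the catalyst is chosen to deliver 17); the closest known reactions are cinchona phase-transfer alkylative dearomatisation–annulations of 3,5-diprenyl acylphloroglucinols with enals and phase-transfer allylations of β-keto ester and glycine imine enolates.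

Step 10
Reactants: 17 methyl (5S)-3-aroyl-5-geranyl-2,4-dihydroxy-5-{3-methyl-2-[(trimethylsilyl)methyl]but-2-en-1-yl}-6-oxocyclohexa-1,3-diene-1-carboxylate
Product: 19 (6S)-4-[3,4-bis(tert-butyldimethylsilyloxy)benzoyl]-6-geranyl-3,5-dihydroxy-6-{3-methyl-2-[(trimethylsilyl)methyl]but-2-en-1-yl}cyclohexa-2,4-dien-1-one, via β-keto acid 18 (not isolated)
Conditions: LiI, pyridine, 90 °C; then 5% aq. citric acid, 0 °C
Reagents that add atoms: none
Why: Iodide demethylates the chelated methyl ester (Krapcho-type dealkoxycarbonylation; pyridine traps MeI and buffers the acid-labile allylsilane), the β-keto acid loses CO2, and the quaternary stereocentre and the silyl ethers are not touched.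

Step 11
Reactants: 19 (6S)-4-aroyl-6-geranyl-3,5-dihydroxy-6-{3-methyl-2-[(trimethylsilyl)methyl]but-2-en-1-yl}cyclohexa-2,4-dien-1-one; 20 prenyl bromide
Product: 21 (6S)-4-[3,4-bis(tert-butyldimethylsilyloxy)benzoyl]-6-geranyl-3,5-dihydroxy-2-(3-methylbut-2-en-1-yl)-6-{3-methyl-2-[(trimethylsilyl)methyl]but-2-en-1-yl}cyclohexa-2,4-dien-1-one
Conditions: LiN(SiMe3)2 (2.1 equiv), THF, −78 °C; then 20, −78 → 0 °C; aq. citric acid
Reagents that add atoms: none
Why: The dianion of the cyclic β-triketone is alkylated at C1, its only unsubstituted and most nucleophilic carbon, the same C-prenylation that is used on dearomatised acylphloroglucinols of the lupulone type.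

Step 12
Reactants: 21 (6S)-4-aroyl-6-geranyl-3,5-dihydroxy-2-prenyl-6-{3-methyl-2-[(trimethylsilyl)methyl]but-2-en-1-yl}cyclohexa-2,4-dien-1-one
Product: 22 (1S,5S)-3-[3,4-bis(tert-butyldimethylsilyloxy)benzoyl]-5-geranyl-4-hydroxy-8,8-dimethyl-7-methylidene-1-(3-methylbut-2-en-1-yl)bicyclo[3.3.1]non-3-ene-2,9-dione
Conditions: reticulated vitreous carbon anode, Pt cathode, undivided cell, constant current (2.2 F mol−1), LiClO4 (0.1 M), 2,6-lutidine (3 equiv), MeOH/THF 1:4, 0 → 25 °C
Reagents that add atoms: none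
Why: The lutidinium enolate of 21 should be the most easily oxidised site; loss of one electron at the anode gives a radical delocalised over O2, C1, C3 and O4, which adds through C1 to C8 of the allylsilane in a 6-endo-trig closure of ring A (C1–C8–C7–C6–C5–C9), and the tertiary β-silyl radical at C7 is oxidised to the cation and desilylated by methanol to the exocyclic alkene, while lutidinium is reduced at the cathode so that no methoxide builds up. The closest known reactions are anodic olefin couplings that end on an allylsilane and the Mn(OAc)3/Cu(OAc)2 oxidative radical cyclisations of dearomatised prenylated acylphloroglucinols. The new C1 stereocentre is fixed by C5, because the two-carbon tether C6–C7 can bridge only the face of the dienone on which it stands, so the bicyclo[3.3.1]nonane can form as one diastereomer only. C1 and not C3 should react because bond formation at C3 would break the aroyl-chelated enol and build a more crowded acyl-bearing quaternary centre, and in the chemical precedents it is the alkyl-bearing carbon that cyclises. C8 and not C7 should be attacked because the electrophilic radical follows the SE2′ polarity of the allylsilane and leaves the silicon-stabilised radical, whereas 5-exo attack at C7 would give a bicyclo[3.2.1]octane without that stabilisation. The allylsilane should win over the geranyl C2′=C3′ bond because it is the more electron-rich π-system and because only the β-silyl radical is drained irreversibly by oxidation and loss of silicon, additions of such stabilised radicals to simple alkenes being able to revert.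

Step 13
Reactants: 22 (1S,5S)-3-aroyl-5-geranyl-4-hydroxy-8,8-dimethyl-7-methylidene-1-prenylbicyclo[3.3.1]non-3-ene-2,9-dione
Product: 23 (1S,5S)-3-[3,4-bis(tert-butyldimethylsilyloxy)benzoyl]-5-geranyl-4-methoxy-8,8-dimethyl-7-methylidene-1-(3-methylbut-2-en-1-yl)bicyclo[3.3.1]non-3-ene-2,9-dione
Conditions: Me3SiCHN2, MeOH/toluene, 0 °C
Reagents that add atoms: trimethylsilyldiazomethane, C[Si](C)(C)C=[N+]=[N-]
Why: O-Methylation of the acidic enol with Me3SiCHN2 is the usual masking of such bicyclic triketones and removes the proton that would consume the borane and the base of the next step.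

Step 14
Reactants: 23 (1S,5S)-3-aroyl-5-geranyl-4-methoxy-8,8-dimethyl-7-methylidene-1-prenylbicyclo[3.3.1]non-3-ene-2,9-dione; 24 1-bromo-2-methylprop-1-ene
Product: 26 (1S,5S,7S)-3-[3,4-bis(tert-butyldimethylsilyloxy)benzoyl]-5-geranyl-4-methoxy-8,8-dimethyl-1,7-bis(3-methylbut-2-en-1-yl)bicyclo[3.3.1]non-3-ene-2,9-dione (7-endo prenyl), via alkylborane 25 (not isolated)
Conditions: 9-BBN dimer, THF, 0 → 40 °C; then 24, PdCl2(dppf) (5 mol %), AsPh3, aq. K3PO4, DMF, 25 → 45 °C
Reagents that add atoms: none
Why: 9-BBN adds to the only 1,1-disubstituted alkene (trisubstituted prenyl and geranyl alkenes react far more slowly) from the open exo face, since the endo face is covered by the C2–C3–C4 bridge, which places hydrogen exo and CH2B endo at C7, and B-alkyl Suzuki–Miyaura coupling with the vinyl bromide turns CH2B into the endo prenyl group (7S).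

Step 15
Reactants: 26 (1S,5S,7S)-3-aroyl-5-geranyl-4-methoxy-8,8-dimethyl-1,7-diprenylbicyclo[3.3.1]non-3-ene-2,9-dione
Product: 27 (1S,5S,7S)-3-(3,4-dihydroxybenzoyl)-5-[(2E)-3,7-dimethylocta-2,6-dien-1-yl]-4-hydroxy-8,8-dimethyl-1,7-bis(3-methylbut-2-en-1-yl)bicyclo[3.3.1]non-3-ene-2,9-dione (CNP0160101.2)
Conditions: LiOH·H2O, dioxane/H2O (degassed, argon), 80 °C; then aq. citric acid, 0 °C
Reagents that add atoms: lithium hydroxide, [Li+].[OH-]
Why: Hydroxide adds to the vinylogous ester and expels methoxide, the standard closing hydrolysis of O-methyl enol ethers of this family, and cleaves the two aryl silyl ethers in the same operation, with no acid that could cyclise the enol onto a prenyl group and no epimerisable stereocentre.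

## Compound list

1 | ethyl 3-methylbut-2-enoate | CCOC(=O)C=C(C)C | starting material
2 | ethyl 2,3-dibromo-3-methylbutanoate (racemic) | CCOC(=O)C(Br)C(C)(C)Br | intermediate
3 | ethyl 2-bromo-3-methylbut-2-enoate | CCOC(=O)C(Br)=C(C)C | intermediate
4 | (chloromethyl)trimethylsilane | C[Si](C)(C)CCl | starting material
5 | [(trimethylsilyl)methyl]magnesium chloride | C[Si](C)(C)C[Mg]Cl | intermediate
6 | [(trimethylsilyl)methyl]zinc chloride | C[Si](C)(C)C[Zn]Cl | intermediate
7 | ethyl 3-methyl-2-[(trimethylsilyl)methyl]but-2-enoate | CCOC(=O)C(C[Si](C)(C)C)=C(C)C | intermediate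
8 | 3-methyl-2-[(trimethylsilyl)methyl]but-2-en-1-ol | OCC(C[Si](C)(C)C)=C(C)C | intermediate
9 | [2-(bromomethyl)-3-methylbut-2-en-1-yl]trimethylsilane | BrCC(C[Si](C)(C)C)=C(C)C | intermediate
10 | methyl 2,4,6-trihydroxybenzoate | COC(=O)c1c(O)cc(O)cc1O | starting material
11 | 3,4-dimethoxybenzoyl chloride | COc1ccc(C(=O)Cl)cc1OC | starting material
12 | methyl 3-(3,4-dimethoxybenzoyl)-2,4,6-trihydroxybenzoate | COC(=O)c1c(O)cc(O)c(C(=O)c2ccc(OC)c(OC)c2)c1O | intermediate
13 | methyl 3-(3,4-dihydroxybenzoyl)-2,4,6-trihydroxybenzoate | COC(=O)c1c(O)cc(O)c(C(=O)c2ccc(O)c(O)c2)c1O | intermediate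
14 | methyl 3-[3,4-bis(tert-butyldimethylsilyloxy)benzoyl]-2,4,6-trihydroxybenzoate | COC(=O)c1c(O)cc(O)c(C(=O)c2ccc(O[Si](C)(C)C(C)(C)C)c(O[Si](C)(C)C(C)(C)C)c2)c1O | intermediate
15 | geranyl bromide, (2E)-1-bromo-3,7-dimethylocta-2,6-diene | CC(C)=CCC/C(C)=C/CBr | starting material
16 | methyl 3-[3,4-bis(tert-butyldimethylsilyloxy)benzoyl]-5-[(2E)-3,7-dimethylocta-2,6-dien-1-yl]-2,4,6-trihydroxybenzoate | COC(=O)c1c(O)c(C/C=C(\C)CCC=C(C)C)c(O)c(C(=O)c2ccc(O[Si](C)(C)C(C)(C)C)c(O[Si](C)(C)C(C)(C)C)c2)c1O | intermediate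
17 | methyl (5S)-3-[3,4-bis(tert-butyldimethylsilyloxy)benzoyl]-5-geranyl-2,4-dihydroxy-5-{3-methyl-2-[(trimethylsilyl)methyl]but-2-en-1-yl}-6-oxocyclohexa-1,3-diene-1-carboxylate | CC(C)=CCC/C(C)=C/C[C@@]1(CC(C[Si](C)(C)C)=C(C)C)C(=O)C(C(=O)OC)=C(O)C(C(=O)c2ccc(O[Si](C)(C)C(C)(C)C)c(O[Si](C)(C)C(C)(C)C)c2)=C1O | intermediate
18 | (5S)-3-[3,4-bis(tert-butyldimethylsilyloxy)benzoyl]-5-geranyl-2,4-dihydroxy-5-{3-methyl-2-[(trimethylsilyl)methyl]but-2-en-1-yl}-6-oxocyclohexa-1,3-diene-1-carboxylic acid | CC(C)=CCC/C(C)=C/C[C@@]1(CC(C[Si](C)(C)C)=C(C)C)C(=O)C(C(=O)O)=C(O)C(C(=O)c2ccc(O[Si](C)(C)C(C)(C)C)c(O[Si](C)(C)C(C)(C)C)c2)=C1O | intermediate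
19 | (6S)-4-[3,4-bis(tert-butyldimethylsilyloxy)benzoyl]-6-geranyl-3,5-dihydroxy-6-{3-methyl-2-[(trimethylsilyl)methyl]but-2-en-1-yl}cyclohexa-2,4-dien-1-one | CC(C)=CCC/C(C)=C/C[C@@]1(CC(C[Si](C)(C)C)=C(C)C)C(=O)C=C(O)C(C(=O)c2ccc(O[Si](C)(C)C(C)(C)C)c(O[Si](C)(C)C(C)(C)C)c2)=C1O | intermediate
20 | prenyl bromide, 1-bromo-3-methylbut-2-ene | CC(C)=CCBr | starting material
21 | (6S)-4-[3,4-bis(tert-butyldimethylsilyloxy)benzoyl]-6-geranyl-3,5-dihydroxy-2-(3-methylbut-2-en-1-yl)-6-{3-methyl-2-[(trimethylsilyl)methyl]but-2-en-1-yl}cyclohexa-2,4-dien-1-one | CC(C)=CCC/C(C)=C/C[C@@]1(CC(C[Si](C)(C)C)=C(C)C)C(=O)C(CC=C(C)C)=C(O)C(C(=O)c2ccc(O[Si](C)(C)C(C)(C)C)c(O[Si](C)(C)C(C)(C)C)c2)=C1O | intermediate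
22 | (1S,5S)-3-[3,4-bis(tert-butyldimethylsilyloxy)benzoyl]-5-geranyl-4-hydroxy-8,8-dimethyl-7-methylidene-1-(3-methylbut-2-en-1-yl)bicyclo[3.3.1]non-3-ene-2,9-dione | CC(C)=CCC/C(C)=C/C[C@]12CC(=C)C(C)(C)[C@](CC=C(C)C)(C(=O)C(C(=O)c3ccc(O[Si](C)(C)C(C)(C)C)c(O[Si](C)(C)C(C)(C)C)c3)=C1O)C2=O | intermediate
23 | (1S,5S)-3-[3,4-bis(tert-butyldimethylsilyloxy)benzoyl]-5-geranyl-4-methoxy-8,8-dimethyl-7-methylidene-1-(3-methylbut-2-en-1-yl)bicyclo[3.3.1]non-3-ene-2,9-dione | CC(C)=CCC/C(C)=C/C[C@]12CC(=C)C(C)(C)[C@](CC=C(C)C)(C(=O)C(C(=O)c3ccc(O[Si](C)(C)C(C)(C)C)c(O[Si](C)(C)C(C)(C)C)c3)=C1OC)C2=O | intermediate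
24 | 1-bromo-2-methylprop-1-ene | CC(C)=CBr | starting material
25 | (1S,5S,7S)-7-[(9-borabicyclo[3.3.1]nonan-9-yl)methyl]-3-[3,4-bis(tert-butyldimethylsilyloxy)benzoyl]-5-geranyl-4-methoxy-8,8-dimethyl-1-(3-methylbut-2-en-1-yl)bicyclo[3.3.1]non-3-ene-2,9-dione (7-endo) | CC(C)=CCC/C(C)=C/C[C@]12C[C@H](CB4C5CCCC4CCC5)C(C)(C)[C@](CC=C(C)C)(C(=O)C(C(=O)c3ccc(O[Si](C)(C)C(C)(C)C)c(O[Si](C)(C)C(C)(C)C)c3)=C1OC)C2=O | intermediate
26 | (1S,5S,7S)-3-[3,4-bis(tert-butyldimethylsilyloxy)benzoyl]-5-geranyl-4-methoxy-8,8-dimethyl-1,7-bis(3-methylbut-2-en-1-yl)bicyclo[3.3.1]non-3-ene-2,9-dione (7-endo prenyl) | CC(C)=CCC/C(C)=C/C[C@]12C[C@H](CC=C(C)C)C(C)(C)[C@](CC=C(C)C)(C(=O)C(C(=O)c3ccc(O[Si](C)(C)C(C)(C)C)c(O[Si](C)(C)C(C)(C)C)c3)=C1OC)C2=O | intermediate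
27 | (1S,5S,7S)-3-(3,4-dihydroxybenzoyl)-5-[(2E)-3,7-dimethylocta-2,6-dien-1-yl]-4-hydroxy-8,8-dimethyl-1,7-bis(3-methylbut-2-en-1-yl)bicyclo[3.3.1]non-3-ene-2,9-dione (7-endo prenyl) | CC(C)=CCC/C(C)=C/C[C@]12C[C@H](CC=C(C)C)C(C)(C)[C@](CC=C(C)C)(C(=O)C(C(=O)c3ccc(O)c(O)c3)=C1O)C2=O | target

## Step count and risks

Total step count: 15. Longest linear sequence: 11 steps (10 → 27 through steps 5–15; the allylsilane branch 1 → 9 → 27 through steps 1–4 and 9–15 is also 11).

Steps most likely to fail:

1. Step 9 (proposed new method). What may go wrong: the chiral ion pair may not discriminate the two faces of C5 well enough, so that material of low enantiomeric purity results, or O-alkylation may compete with C-alkylation. Fallback with known chemistry, setting out from 16: alkylation with 9 under achiral conditions (Cs2CO3, nBu4NBr, toluene, 0 °C, a conventional dearomative C-alkylation of an acylphloroglucinol) should give the racemic ester F1. F1 is then resolved by preparative chromatography on a chiral stationary phase (supercritical CO2/MeOH on cellulose tris(3,5-dimethylphenylcarbamate)); the (5S)-enantiomer is 17, where the route is rejoined.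

2. Step 12 (key step). What may go wrong: electron transfer at the anode may not be selective for the enolate, so that the tetrasubstituted allylsilane or the product enolate is oxidised and fragments or is captured by methanol; the slow closure between two fully substituted carbons also gives the C1 radical time to add 5-exo to the geranyl C2′=C3′ bond. Fallback, setting out from 16 and returning at 22:
   - Alkylation under the conditions of step 9 with 1-bromo-2,3-dimethylbut-2-ene gives the silicon-free ester F2.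
   - LiI in pyridine removes the methoxycarbonyl group through the β-keto acid F3 and gives the dienone F4.
   - C1 prenylation as in step 11 gives the silicon-free precursor F5.
   - F5 is oxidised with Mn(OAc)3·2H2O and Cu(OAc)2·H2O in AcOH at 25 °C: inner-sphere oxidation of the enolate bound to trivalent manganese, 6-endo closure onto the tetrasubstituted alkene, and oxidation of the tertiary C7 radical by divalent copper with loss of a methyl hydrogen, which favours the less substituted exocyclic alkene. This is the established oxidative radical cyclisation of dearomatised acylphloroglucinols; it takes the electrode out of the problem and ends the sequence by a fast, irreversible copper step, and it should give 22 directly. It does not by itself remove the competing 5-exo addition to the geranyl C2′=C3′ bond.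

3. Step 14. What may go wrong: hydroboration of the neopentyl-type methylene may be slow enough for reduction of the aryl ketone or hydroboration of the trisubstituted alkenes to intervene, or the hindered alkylborane may transfer poorly in the coupling. Fallback, setting out from 23 and returning at 26: hydroformylation of the 1,1-disubstituted alkene (Rh(acac)(CO)2, PPh3, CO/H2, toluene, 70 °C), anti-Markovnikov and from the exo face, should give the endo aldehyde F6. A Wittig reaction of F6 with isopropylidenetriphenylphosphorane (THF, −78 → 0 °C) turns CH2CHO into the prenyl group and gives 26.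

Further compounds
F1 | step 9 | racemic methyl 3-[3,4-bis(tert-butyldimethylsilyloxy)benzoyl]-5-geranyl-2,4-dihydroxy-5-{3-methyl-2-[(trimethylsilyl)methyl]but-2-en-1-yl}-6-oxocyclohexa-1,3-diene-1-carboxylate | CC(C)=CCC/C(C)=C/CC1(CC(C[Si](C)(C)C)=C(C)C)C(=O)C(C(=O)OC)=C(O)C(C(=O)c2ccc(O[Si](C)(C)C(C)(C)C)c(O[Si](C)(C)C(C)(C)C)c2)=C1O
F2 | step 12 | methyl (5S)-3-[3,4-bis(tert-butyldimethylsilyloxy)benzoyl]-5-(2,3-dimethylbut-2-en-1-yl)-5-geranyl-2,4-dihydroxy-6-oxocyclohexa-1,3-diene-1-carboxylate | CC(C)=CCC/C(C)=C/C[C@@]1(CC(C)=C(C)C)C(=O)C(C(=O)OC)=C(O)C(C(=O)c2ccc(O[Si](C)(C)C(C)(C)C)c(O[Si](C)(C)C(C)(C)C)c2)=C1O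
F3 | step 12 | (5S)-3-[3,4-bis(tert-butyldimethylsilyloxy)benzoyl]-5-(2,3-dimethylbut-2-en-1-yl)-5-geranyl-2,4-dihydroxy-6-oxocyclohexa-1,3-diene-1-carboxylic acid | CC(C)=CCC/C(C)=C/C[C@@]1(CC(C)=C(C)C)C(=O)C(C(=O)O)=C(O)C(C(=O)c2ccc(O[Si](C)(C)C(C)(C)C)c(O[Si](C)(C)C(C)(C)C)c2)=C1O
F4 | step 12 | (6S)-4-[3,4-bis(tert-butyldimethylsilyloxy)benzoyl]-6-(2,3-dimethylbut-2-en-1-yl)-6-geranyl-3,5-dihydroxycyclohexa-2,4-dien-1-one | CC(C)=CCC/C(C)=C/C[C@@]1(CC(C)=C(C)C)C(=O)C=C(O)C(C(=O)c2ccc(O[Si](C)(C)C(C)(C)C)c(O[Si](C)(C)C(C)(C)C)c2)=C1O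
F5 | step 12 | (6S)-4-[3,4-bis(tert-butyldimethylsilyloxy)benzoyl]-6-(2,3-dimethylbut-2-en-1-yl)-6-geranyl-3,5-dihydroxy-2-(3-methylbut-2-en-1-yl)cyclohexa-2,4-dien-1-one | CC(C)=CCC/C(C)=C/C[C@@]1(CC(C)=C(C)C)C(=O)C(CC=C(C)C)=C(O)C(C(=O)c2ccc(O[Si](C)(C)C(C)(C)C)c(O[Si](C)(C)C(C)(C)C)c2)=C1O
F6 | step 14 | (1S,5S,7R)-3-[3,4-bis(tert-butyldimethylsilyloxy)benzoyl]-5-geranyl-4-methoxy-8,8-dimethyl-1-(3-methylbut-2-en-1-yl)-7-(2-oxoethyl)bicyclo[3.3.1]non-3-ene-2,9-dione (7-endo side chain) | CC(C)=CCC/C(C)=C/C[C@]12C[C@H](CC=O)C(C)(C)[C@](CC=C(C)C)(C(=O)C(C(=O)c3ccc(O[Si](C)(C)C(C)(C)C)c(O[Si](C)(C)C(C)(C)C)c3)=C1OC)C2=O
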